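**Plan**

- Feature used: C1–C6 of the target is a 2,3-epoxy-4-en-6-one acid. The trans oxirane (C2, C3, O) lies between the C1 carboxyl and the C4=C5 alkene of the C6 ketone, so it is one epoxidised double bond of a linear 2,4-diene with a carbonyl at each end. If C1 is an aldehyde, that end alone can bind a chiral amine.
- Retrosynthetic cuts, in order: C1 acid to aldehyde (oxidation level only); the C2–O and C3–O bonds of the oxirane; the C2=C3 alkene (Wittig, removes C1–C2); the C3–C6 oxo-enal back to a furan ring; the C6–C7 bond (furyl anion plus C16 bromide).
- Forward: the chain is joined first (C6–C7), the furan is opened to the E 4-oxo-enal, the formyl ylide adds C1–C2, the single ring (the oxirane) closes in the amine-catalysed epoxidation, and C1 is oxidised last.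
- Stereochemistry: C2 and C3 both come from the chiral diarylprolinol silyl ether in the epoxidation. The C4=C5 E geometry comes from the base-equilibrated furan opening and is not touched afterwards.

Key step: step 4

Assumption: the sense of induction in step 4 is assigned from the face-shielding model for iminium ions of diarylprolinol silyl ethers (oxygen enters anti to the CAr2(OSiMe3) group of the E,s-trans ion), which calls for the (S)-catalyst; if a correlation of the epoxy aldehyde showed the other sense, the enantiomeric catalyst would be the only change.

**Route**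

Step 1
Reactants: 1 furan; 2 1-bromohexadecane
Product: 4 2-hexadecylfuran, via 2-furyllithium 3 (not isolated)
Conditions: n-BuLi, THF, −78 to 0 °C; then 2, DMPU, 0 °C to rt
Reagents that add atoms: none
Why: n-BuLi removes the acidic C2 proton next to the furan oxygen (directed lithiation), and the resulting 2-furyllithium displaces bromide from the unhindered primary bromide in an SN2 alkylation that DMPU accelerates, forming the future C6–C7 bond.

Step 2
Reactants: 4 2-hexadecylfuran
Product: 6 (E)-4-oxoicos-2-enal, via (Z)-4-oxoicos-2-enal 5 (not isolated)
Conditions: NBS, NaHCO3, acetone/THF/H2O, −20 °C; then pyridine, rt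
Reagents that add atoms: water, O
Why: In this oxidative ring opening of a 2-alkylfuran, NBS brominates the electron-rich furan, water adds across the 2,5-positions and HBr is lost to unmask the Z 4-oxo-enal, which pyridine equilibrates by reversible conjugate addition to the more stable E isomer that becomes C4=C5.

Step 3
Reactants: 6 (E)-4-oxoicos-2-enal; 7 (triphenylphosphoranylidene)acetaldehyde
Product: 8 (2E,4E)-6-oxodocosa-2,4-dienal
Conditions: toluene, 60 °C, 7 not in excess
Reagents that add atoms: none
Why: In this Wittig olefination the carbonyl-stabilised ylide should attack only the aldehyde of 6, because stabilised ylides do not olefinate conjugated ketones under these conditions, and should give the E alkene C2=C3 as stabilised ylides do, while holding 7 at one equivalent limits a second homologation of the product aldehyde.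

Step 4
Reactants: 8 (2E,4E)-6-oxodocosa-2,4-dienal
Product: 11 (2S,3R)-3-[(1E)-3-oxononadec-1-en-1-yl]oxirane-2-carbaldehyde, via dienyl iminium ion 9 (not isolated), via 3-hydroperoxy enamine 10 (not isolated)
Conditions: (S)-2-[bis(3,5-bis(trifluoromethyl)phenyl)(trimethylsilyloxy)methyl]pyrrolidine (10 mol %), 35% aq. H2O2, CH2Cl2, rt
Reagents that add atoms: hydrogen peroxide, OO
Why: The amine condenses with the aldehyde of 8 (the more hindered conjugated ketone should not compete) to give the E,s-trans dienyl iminium ion 9, neutral H2O2 adds to C3, and the enamine carbon C2 of 10 displaces water from the proximal peroxide oxygen before hydrolysis releases 11 and the amine. The closest known reaction type is the diarylprolinol silyl ether catalysed H2O2 epoxidation of enals, established for enals carrying alkyl, aryl or ester groups on the β-carbon. The oxirane, the only ring made, closes in 3-exo-tet mode at oxygen, and the trans arrangement results because 10 closes from the rotamer that keeps the C4 alkenyl group anti to C1. C3 is controlled by the CAr2(OSiMe3) group of the catalyst, which covers one face of the planar iminium ion so that oxygen enters from the other (3R with the S catalyst), and C2 is controlled by the same group because the enamine carbon can only reach that oxygen from the face on which it already sits (2S). The step needs oxygen at C2=C3 and not at C4=C5; the substrate secures this because only the aldehyde terminus forms an iminium ion, C3 is its β-carbon and the only position from which a three-membered ring can close onto the enamine carbon, and C5, the other carbon activated through the iminium ion, is the α-carbon of the ketone and so is polarised against nucleophilic attack. Without added base there is no hydroperoxide anion for Weitz–Scheffer attack at C4 of the enone.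

Step 5
Reactants: 11 (2S,3R)-3-[(1E)-3-oxononadec-1-en-1-yl]oxirane-2-carbaldehyde
Product: 12 (2S,3R)-3-[(1E)-3-oxononadec-1-en-1-yl]oxirane-2-carboxylic acid
Conditions: NaClO2, NaH2PO4, 2-methyl-2-butene, t-BuOH/THF/H2O, 0 °C to rt
Reagents that add atoms: sodium chlorite, [Na+].[O-]Cl=O
Why: In this Pinnick oxidation chlorous acid adds to the aldehyde and fragments to the acid and HOCl, which 2-methyl-2-butene traps, so the epoxide, the enone and the C2 stereocentre (an oxirane carbon that does not enolise in the weakly acidic buffer) should stay untouched.

**Compound list**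

1 | furan | c1ccoc1 | starting material
2 | 1-bromohexadecane | CCCCCCCCCCCCCCCCBr | starting material
3 | 2-furyllithium | [Li]c1ccco1 | intermediate
4 | 2-hexadecylfuran | CCCCCCCCCCCCCCCCc1ccco1 | intermediate
5 | (Z)-4-oxoicos-2-enal | CCCCCCCCCCCCCCCCC(=O)/C=C\C=O | intermediate
6 | (E)-4-oxoicos-2-enal | CCCCCCCCCCCCCCCCC(=O)/C=C/C=O | intermediate
7 | (triphenylphosphoranylidene)acetaldehyde | O=CC=P(c1ccccc1)(c1ccccc1)c1ccccc1 | starting material
8 | (2E,4E)-6-oxodocosa-2,4-dienal | CCCCCCCCCCCCCCCCC(=O)/C=C/C=C/C=O | intermediate
9 | (2S)-2-{bis[3,5-bis(trifluoromethyl)phenyl](trimethylsilyloxy)methyl}-1-[(2E,4E)-6-oxodocosa-2,4-dienylidene]pyrrolidinium, E at C=N (cation) | CCCCCCCCCCCCCCCCC(=O)/C=C/C=C/C=[N+]1\CCC[C@H]1C(O[Si](C)(C)C)(c1cc(cc(c1)C(F)(F)F)C(F)(F)F)c1cc(cc(c1)C(F)(F)F)C(F)(F)F | intermediate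
10 | (2S)-2-{bis[3,5-bis(trifluoromethyl)phenyl](trimethylsilyloxy)methyl}-1-[(1E,3R,4E)-3-hydroperoxy-6-oxodocosa-1,4-dien-1-yl]pyrrolidine | CCCCCCCCCCCCCCCCC(=O)/C=C/[C@@H](OO)/C=C/N1CCC[C@H]1C(O[Si](C)(C)C)(c1cc(cc(c1)C(F)(F)F)C(F)(F)F)c1cc(cc(c1)C(F)(F)F)C(F)(F)F | intermediate
11 | (2S,3R)-3-[(1E)-3-oxononadec-1-en-1-yl]oxirane-2-carbaldehyde | CCCCCCCCCCCCCCCCC(=O)/C=C/[C@H]1O[C@@H]1C=O | intermediate
12 | (2S,3R)-3-[(1E)-3-oxononadec-1-en-1-yl]oxirane-2-carboxylic acid, i.e. (2S,3R,4E)-2,3-epoxy-6-oxodocos-4-enoic acid | CCCCCCCCCCCCCCCCC(=O)/C=C/[C@H]1O[C@@H]1C(=O)O | target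

**Step count and risks**

Total steps: 5. Longest linear sequence: 5 steps (from 1 or 2 to 12).

Steps most likely to fail:

1. Step 4. Oxygen may be delivered to the wrong alkene, either by peroxide addition at C5 of the vinylogous iminium ion or by base-mediated attack at C4 of the enone. The amine may also be tied up by conjugate addition to the doubly activated diene, and reversible peroxide addition may erode the enantio- or diastereoselectivity. Fallback, setting out from 8 and returning at 11: the aldehyde alone is reduced with NaBH(OAc)3 in THF to (2E,4E)-1-hydroxydocosa-2,4-dien-6-one F1. The allylic hydroxyl then directs a Katsuki–Sharpless epoxidation (Ti(OiPr)4, D-(−)-diethyl tartrate, t-BuOOH, 4 Å molecular sieves, CH2Cl2, −20 °C) to C2=C3 only, since the enone alkene is neither allylic to the hydroxyl nor electron-rich. This should give [(2R,3R)-3-[(1E)-3-oxononadec-1-en-1-yl]oxiran-2-yl]methanol F2. Dess–Martin oxidation buffered with NaHCO3 in CH2Cl2 then gives 11.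

2. Step 3. The product dienal may compete with 6 for the ylide (double homologation), the ylide may add in conjugate fashion to the ene-dicarbonyl unit, and the sensitive oxo-enal may oligomerise on heating. Fallback, setting out from 6 and returning at 8: the ylide made from (1,3-dioxolan-2-ylmethyl)triphenylphosphonium bromide and t-BuOK in THF is added at −78 °C, so that the new aldehyde stays masked while ylide is present. This should give 2-[(3E)-5-oxohenicosa-1,3-dien-1-yl]-1,3-dioxolane F3 as a mixture at the new alkene. Dilute aqueous HCl in THF with a trace of iodine then hydrolyses the acetal and equilibrates the diene to the E,E form, giving 8.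

3. Step 2. The long-chain furan may dissolve poorly in the cold aqueous medium, which invites over-bromination, and the oxo-enal may decompose during the base-induced Z to E equilibration. Fallback, setting out from 2 and returning at 6: 2 is converted with Mg in THF into hexadecylmagnesium bromide F4, which is added at −78 °C to the aldehyde of commercial (E)-4,4-dimethoxybut-2-enal to give racemic (E)-1,1-dimethoxyicos-2-en-4-ol F5. Allylic oxidation with MnO2 in CH2Cl2 gives (E)-1,1-dimethoxyicos-2-en-4-one F6, and p-TsOH (cat.) in acetone/H2O releases the aldehyde to give 6 with the E alkene already in place.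

Further compounds
F1 | step 4 | (2E,4E)-1-hydroxydocosa-2,4-dien-6-one | CCCCCCCCCCCCCCCCC(=O)/C=C/C=C/CO
F2 | step 4 | [(2R,3R)-3-[(1E)-3-oxononadec-1-en-1-yl]oxiran-2-yl]methanol | CCCCCCCCCCCCCCCCC(=O)/C=C/[C@H]1O[C@@H]1CO
F3 | step 3 | 2-[(3E)-5-oxohenicosa-1,3-dien-1-yl]-1,3-dioxolane (1E/1Z mixture) | CCCCCCCCCCCCCCCCC(=O)/C=C/C=CC1OCCO1
F4 | step 2 | hexadecylmagnesium bromide | CCCCCCCCCCCCCCCC[Mg]Br
F5 | step 2 | (E)-1,1-dimethoxyicos-2-en-4-ol (racemic) | CCCCCCCCCCCCCCCCC(O)/C=C/C(OC)OC
F6 | step 2 | (E)-1,1-dimethoxyicos-2-en-4-one | CCCCCCCCCCCCCCCCC(=O)/C=C/C(OC)OC
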